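**Assumption:** the target is the trans-(2R,3R) isomer exactly as drawn (both benzodioxane carbons R, my CIP assignment from the SMILES), and a ketoreductase with syn-(2S,3R) selectivity for keto ester 7 can be found by screening a commercial KRED panel. The route is a paper design; no step has been run.

## Retrosynthetic overview

1. Target ⇐ tri-O-benzyl flavone 17 (hydrogenolysis). The pyranone ring is formed last, by I2/DMSO oxidative cyclisation of 2'-hydroxychalcone 16, made from aldehyde 13 and acetophenone 15.
2. The 1,4-benzodioxane ring is formed first, by intramolecular Cu-catalysed aryl C–O coupling of a threo-(1R,2R) 1-aryl-2-(2-iodoaryloxy)propanol. The coupling retains both stereocentres, so threo gives trans.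
3. Both stereocentres come from one ketoreductase-mediated dynamic kinetic reduction of the racemic, configurationally labile α-aryloxy-β-keto ester 7.
4. Keto ester 7 ⇐ aldol then oxidation of aryloxyacetate 4 with O-benzylvanillin 5. Compound 4 comes from methyl 5-iodovanillate and ethyl bromoacetate, which fixes O4'–Cβ and leaves iodine at C3'.
5. Ring order: dioxane ring, then pyranone ring.

## Route

**Step 1**
Reactants: 1, methyl vanillate
Product: 2, methyl 4-hydroxy-3-iodo-5-methoxybenzoate
Conditions: NIS (1.05 equiv), TsOH·H2O (10 mol%), MeCN, rt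
Reagents that add atoms: N-iodosuccinimide, O=C1CCC(=O)N1I
Why: Electrophilic aromatic iodination directed ortho to the free phenol; para is blocked by the ester, so C5 is the only activated open site.

**Step 2**
Reactants: 2; 3, ethyl bromoacetate
Product: 4, methyl 4-(2-ethoxy-2-oxoethoxy)-3-iodo-5-methoxybenzoate
Conditions: K2CO3, DMF, 60 °C
Reagents that add atoms: ethyl bromoacetate (3), CCOC(=O)CBr
Why: Williamson etherification with an unhindered primary α-bromo ester works even on the 2,6-disubstituted phenoxide, and it attaches the future Cβ to O4' unambiguously.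

**Step 3**
Reactants: 4; 5, 4-(benzyloxy)-3-methoxybenzaldehyde
Product: 6, ethyl 3-[4-(benzyloxy)-3-methoxyphenyl]-3-hydroxy-2-[2-iodo-6-methoxy-4-(methoxycarbonyl)phenoxy]propanoate (racemic syn/anti mixture)
Conditions: LiHMDS (1.1 equiv), THF, –78 °C; then 5; AcOH quench at –78 °C
Reagents that add atoms: none (5 is a numbered reactant)
Why: Ester-enolate aldol addition as used for β-O-4 lignin models; the stereochemical outcome does not matter because both centres are erased or made labile in step 4.

**Step 4**
Reactants: 6
Product: 7, ethyl 3-[4-(benzyloxy)-3-methoxyphenyl]-2-[2-iodo-6-methoxy-4-(methoxycarbonyl)phenoxy]-3-oxopropanoate (racemic, configurationally labile)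
Conditions: Dess–Martin periodinane, NaHCO3, CH2Cl2, 0 °C to rt
Reagents that add atoms: none
Why: Dess–Martin oxidation of the benzylic alcohol under neutral conditions gives the α-aryloxy-β-keto ester, and the aryl iodide, esters and benzyl ether are inert.

**Step 5**
Reactants: 7
Product: 8, ethyl (2S,3R)-3-[4-(benzyloxy)-3-methoxyphenyl]-3-hydroxy-2-[2-iodo-6-methoxy-4-(methoxycarbonyl)phenoxy]propanoate (syn/threo)
Conditions: ketoreductase (KRED, syn-(2S,3R)-selective), NADP+ (cat.), i-PrOH (10% v/v, terminal reductant), KPi buffer pH 7.0–7.5, DMSO (15% v/v), 30 °C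
Reagents that add atoms: none
Why: Ketoreductase dynamic reductive kinetic resolution: the C2–H between ketone, ester and aryloxy epimerises in the buffer while the enzyme reduces only the (2S)-keto ester with face-selective hydride delivery from NADPH, so C3 (R) and C2 (S) are both set in one catalytic asymmetric step.

**Step 6**
Reactants: 8
Product: 9, (1R,2R)-1-[4-(benzyloxy)-3-methoxyphenyl]-2-[4-(hydroxymethyl)-2-iodo-6-methoxyphenoxy]propane-1,3-diol (threo)
Conditions: DIBAL-H (7 equiv), THF, –78 to 0 °C; Rochelle salt work-up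
Reagents that add atoms: none
Why: Hydride reduction of both esters to primary alcohols without touching the aryl iodide or either stereocentre; Cβ is no longer epimerisable and its descriptor changes from S to R only through CIP priorities.

**Step 7**
Reactants: 9
Product: 10, (1R,2R)-1-[4-(benzyloxy)-3-methoxyphenyl]-3-[(tert-butyldiphenylsilyl)oxy]-2-[4-{[(tert-butyldiphenylsilyl)oxy]methyl}-2-iodo-6-methoxyphenoxy]propan-1-ol
Conditions: TBDPSCl (2.2 equiv), imidazole, CH2Cl2, 0 °C to rt
Reagents that add atoms: tert-butyl(chloro)diphenylsilane, CC(C)(C)[Si](Cl)(c1ccccc1)c1ccccc1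
Why: Steric discrimination in silylation protects both primary alcohols and leaves only the hindered secondary benzylic OH free; TBDPS is chosen because it resists O-to-O migration under the basic coupling that follows.

**Step 8**
Reactants: 10
Product: 11, (2R,3R)-2-[4-(benzyloxy)-3-methoxyphenyl]-5-methoxy-3,7-bis{[(tert-butyldiphenylsilyl)oxy]methyl}-2,3-dihydro-1,4-benzodioxine (trans)
Conditions: CuI (20 mol%), 3,4,7,8-tetramethyl-1,10-phenanthroline (40 mol%), Cs2CO3 (2 equiv), toluene (0.05 M), 110 °C, Ar
Reagents that add atoms: none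
Why: Intramolecular Ullmann-type O-arylation of the secondary alkoxide onto the ortho C–I bond closes the six-membered ring; no bond at either stereocentre is broken, so the threo-(1R,2R) alcohol gives the trans-(2R,3R) benzodioxane with the aryl-bearing carbon on O3'.

**Step 9**
Reactants: 11
Product: 12, [(2R,3R)-3-[4-(benzyloxy)-3-methoxyphenyl]-8-methoxy-2,3-dihydro-1,4-benzodioxine-2,6-diyl]dimethanol
Conditions: TBAF (2.5 equiv), THF, 0 °C to rt
Reagents that add atoms: none
Why: Fluoride desilylation frees both primary alcohols; benzyl ethers and the benzodioxane are unaffected.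

**Step 10**
Reactants: 12
Product: 13, (2R,3R)-3-[4-(benzyloxy)-3-methoxyphenyl]-2-(hydroxymethyl)-8-methoxy-2,3-dihydro-1,4-benzodioxine-6-carbaldehyde
Conditions: activated MnO2 (15 equiv), CH2Cl2, rt
Reagents that add atoms: none
Why: MnO2 oxidises the benzylic alcohol chemoselectively and leaves the aliphatic CH2OH untouched.

**Step 11**
Reactants: 14, 2',4',6'-trihydroxyacetophenone
Product: 15, 1-[2,4-bis(benzyloxy)-6-hydroxyphenyl]ethan-1-one
Conditions: BnBr (2.05 equiv), K2CO3, DMF, rt
Reagents that add atoms: benzyl bromide, BrCc1ccccc1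
Why: Williamson benzylation; one ortho OH stays hydrogen-bonded to the ketone and is much less nucleophilic, so the 4,6-dibenzyl ether is the main product.

**Step 12**
Reactants: 13; 15
Product: 16, (E)-1-[2,4-bis(benzyloxy)-6-hydroxyphenyl]-3-[(2R,3R)-3-(4-benzyloxy-3-methoxyphenyl)-2-(hydroxymethyl)-8-methoxy-2,3-dihydro-1,4-benzodioxin-6-yl]prop-2-en-1-one
Conditions: KOH (50% aq., 10 equiv), EtOH/THF, rt, 24–48 h
Reagents that add atoms: none (15 is a numbered reactant)
Why: Claisen–Schmidt condensation of a non-enolisable aldehyde with the acetophenone gives the E-chalcone; neither benzodioxane C–H is acidic, so the stereocentres are stable to hydroxide.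

**Step 13**
Reactants: 16
Product: 17, 5,7-bis(benzyloxy)-2-[(2R,3R)-3-(4-benzyloxy-3-methoxyphenyl)-2-(hydroxymethyl)-8-methoxy-2,3-dihydro-1,4-benzodioxin-6-yl]-4H-chromen-4-one
Conditions: I2 (0.2 equiv), DMSO, 130 °C, 1–2 h; aq. Na2S2O3 work-up
Reagents that add atoms: none
Why: Iodine/DMSO oxidative cyclisation of the 2'-hydroxychalcone (oxa-Michael then dehydrogenation) builds the flavone; free aliphatic OH groups survive iodine dehydrogenation (as in hesperidin to diosmin), and any reversible benzylic ionisation would return the trans isomer under Cβ control.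

**Step 14**
Reactants: 17
Product: 18, 5'-methoxyhydnocarpin
Conditions: H2 (1 atm), 10% Pd/C, THF/MeOH, rt; stop at complete debenzylation
Reagents that add atoms: none
Why: Hydrogenolysis removes the three aryl benzyl ethers under mild conditions that are expected to spare the flavone C2=C3 bond and the cyclic benzylic ether; any 5-O-benzyl lost in step 13 converges here.

## Compound list

1 | methyl vanillate | COC(=O)c1ccc(O)c(OC)c1 | starting material
2 | methyl 4-hydroxy-3-iodo-5-methoxybenzoate | COC(=O)c1cc(I)c(O)c(OC)c1 | intermediate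
3 | ethyl bromoacetate | CCOC(=O)CBr | starting material
4 | methyl 4-(2-ethoxy-2-oxoethoxy)-3-iodo-5-methoxybenzoate | CCOC(=O)COc1c(I)cc(C(=O)OC)cc1OC | intermediate
5 | 4-(benzyloxy)-3-methoxybenzaldehyde | COc1cc(C=O)ccc1OCc1ccccc1 | starting material
6 | aldol adduct, racemic syn/anti | COc1cc(C(O)C(Oc2c(I)cc(C(=O)OC)cc2OC)C(=O)OCC)ccc1OCc1ccccc1 | intermediate
7 | α-aryloxy-β-keto ester, racemic and labile | COc1cc(C(=O)C(Oc2c(I)cc(C(=O)OC)cc2OC)C(=O)OCC)ccc1OCc1ccccc1 | intermediate
8 | (2S,3R)-syn hydroxy ester | COc1cc([C@@H](O)[C@H](Oc2c(I)cc(C(=O)OC)cc2OC)C(=O)OCC)ccc1OCc1ccccc1 | intermediate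
9 | (1R,2R)-threo triol | COc1cc([C@@H](O)[C@H](Oc2c(I)cc(CO)cc2OC)CO)ccc1OCc1ccccc1 | intermediate
10 | (1R,2R) bis-TBDPS ether, free secondary OH | COc1cc([C@@H](O)[C@H](Oc2c(I)cc(CO[Si](c3ccccc3)(c3ccccc3)C(C)(C)C)cc2OC)CO[Si](c2ccccc2)(c2ccccc2)C(C)(C)C)ccc1OCc1ccccc1 | intermediate
11 | trans-(2R,3R) benzodioxane bis-TBDPS ether | COc1cc([C@H]2Oc3cc(CO[Si](c4ccccc4)(c4ccccc4)C(C)(C)C)cc(OC)c3O[C@@H]2CO[Si](c2ccccc2)(c2ccccc2)C(C)(C)C)ccc1OCc1ccccc1 | intermediate
12 | trans-(2R,3R) benzodioxane diol | COc1cc([C@H]2Oc3cc(CO)cc(OC)c3O[C@@H]2CO)ccc1OCc1ccccc1 | intermediate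
13 | trans-(2R,3R) benzodioxane aldehyde | COc1cc([C@H]2Oc3cc(C=O)cc(OC)c3O[C@@H]2CO)ccc1OCc1ccccc1 | intermediate
14 | 2',4',6'-trihydroxyacetophenone | CC(=O)c1c(O)cc(O)cc1O | starting material
15 | 1-[2,4-bis(benzyloxy)-6-hydroxyphenyl]ethan-1-one | CC(=O)c1c(O)cc(OCc2ccccc2)cc1OCc1ccccc1 | intermediate
16 | (E)-2'-hydroxychalcone | COc1cc([C@H]2Oc3cc(/C=C/C(=O)c4c(O)cc(OCc5ccccc5)cc4OCc4ccccc4)cc(OC)c3O[C@@H]2CO)ccc1OCc1ccccc1 | intermediate
17 | tri-O-benzyl flavone | COc1cc([C@H]2Oc3cc(-c4cc(=O)c5c(OCc6ccccc6)cc(OCc6ccccc6)cc5o4)cc(OC)c3O[C@@H]2CO)ccc1OCc1ccccc1 | intermediate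
18 | 5'-methoxyhydnocarpin | COc1cc([C@H]2Oc3cc(-c4cc(=O)c5c(O)cc(O)cc5o4)cc(OC)c3O[C@@H]2CO)ccc1O | target

## Summary

Total steps: 14. Longest linear sequence: 13 (steps 1–10, then 12–14); step 11 is a one-step side branch.

Three steps most likely to fail:

- **Step 5 (KRED dynamic kinetic reduction).** The bulky diaryl keto ester may be poorly accepted or reduced with the wrong diastereoselectivity. Fallback: replace the biocatalyst with a chemocatalytic dynamic kinetic resolution, Ru(II)–TsDPEN asymmetric transfer hydrogenation (HCO2H/Et3N) of 7, which has precedent for syn-α-alkoxy-β-hydroxy esters. If only the anti-(2S,3S) product is accessible, keep it and close the ring with inversion at the benzylic carbon instead (iodide to phenol by borylation/oxidation, then intramolecular Mitsunobu).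
- **Step 8 (Cu-catalysed ring closure).** The hindered secondary benzylic alkoxide may couple slowly, or silyl migration or ketone formation may compete. Fallback: convert the aryl iodide of 10 to the phenol (Miyaura borylation, then H2O2) and close the ring with acid (TsOH or BF3·OEt2) through the p-benzyloxybenzylic cation, which gives the trans-benzodioxane under thermodynamic control from the Cβ centre.
- **Step 14 (global hydrogenolysis).** Over-reduction of the chromone C2=C3 bond or cleavage of the benzylic C–O bond of the dioxane is possible. Fallback: change the protecting-group plan to MOM ethers (O-MOM-vanillin in step 3 and 2'-hydroxy-4',6'-bis(methoxymethoxy)acetophenone in step 12), so the final deprotection is acidic (HCl/MeOH) and no reductive step is needed.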